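**Retrosynthetic overview**

1. Target 12 is a (2S)-flavanone; the last disconnection is the benzyl ether on the ring B phenol (11 → 12).
2. The pyranone ring (O1–C2–C3–C4–C4a–C8a) is cut at C4–C4a and O1–C8a. Its atoms O1–C2–C3–C4 are the β-lactone (S)-7, and the C4a–C8a edge of ring A is inserted into the lactone acyl–oxygen bond by an ortho-fluoroaryllithium (Li on C4a, F on C8a) made in the flask from 8: a two-atom ring expansion, four to six members.
3. Enabling feature: O1 and the C4 carbonyl are 1,3-related across C2–C3 (a β-oxy ketone, the retron of a β-lactone) and sit on the adjacent carbons C8a and C4a of ring A. The only stereocenter, C2, is the lactone carbinol carbon, whose C–O bond is never broken.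
4. (S)-7 is traced to aryl ester 1: benzylation, Claisen condensation, ruthenium–BINAP hydrogenation of the β-keto ester (sets C2), saponification, carboxyl-activated β-lactonization.
5. Order of ring formation: rings A and B are bought as arenes; the β-lactone ring is closed in step 5 and expanded to the pyranone ring in step 6.

Key step: step 6

Remark: the stereodescriptor of the target is read as (2S), and 1 and 8 are taken as the commercial starting materials.

**Route**

Step 1
Reactants: 1 methyl 3-hydroxy-4,5-dimethoxybenzoate
Product: 2 methyl 3-(benzyloxy)-4,5-dimethoxybenzoate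
Conditions: BnBr, K2CO3, DMF, 60 °C
Reagents that add atoms: benzyl bromide, BrCc1ccccc1
Why: Williamson ether synthesis on the phenoxide, which masks the acidic ring B phenol against the organolithium of step 6 as a benzyl ether that can be removed under neutral conditions at the end.

Step 2
Reactants: 2 methyl 3-(benzyloxy)-4,5-dimethoxybenzoate
Product: 3 methyl 3-[3-(benzyloxy)-4,5-dimethoxyphenyl]-3-oxopropanoate
Conditions: MeOAc, LiN(SiMe3)2 (excess), THF, −78 → 0 °C; then 1 M HCl
Reagents that add atoms: methyl acetate, COC(C)=O
Why: Crossed Claisen condensation of the lithium enolate of methyl acetate with the non-enolizable aryl ester, driven to completion by deprotonation of the β-keto ester product, with methyl acetate chosen so that only one ester alkyl group is present.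

Step 3
Reactants: 3 methyl 3-[3-(benzyloxy)-4,5-dimethoxyphenyl]-3-oxopropanoate
Product: 4 methyl (3S)-3-[3-(benzyloxy)-4,5-dimethoxyphenyl]-3-hydroxypropanoate
Conditions: H2 (10 bar), [RuCl2((R)-BINAP)] (1 mol%), MeOH, 60 °C
Reagents that add atoms: none
Why: Noyori asymmetric hydrogenation of a β-keto ester, in which the substrate chelates the chiral ruthenium hydride through its ketone and ester carbonyls so that hydride reaches one enantioface, the (R)-ligand being the one expected by analogy with simple aroylacetates to give the (S)-carbinol that becomes C2, while the benzyl ether and the arenes are inert to this catalyst.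

Step 4
Reactants: 4 methyl (3S)-3-[3-(benzyloxy)-4,5-dimethoxyphenyl]-3-hydroxypropanoate
Product: 5 (3S)-3-[3-(benzyloxy)-4,5-dimethoxyphenyl]-3-hydroxypropanoic acid
Conditions: LiOH·H2O, THF/H2O, 0 °C; then 1 M HCl to pH 3
Reagents that add atoms: lithium hydroxide, [Li+].[OH-]
Why: Ester saponification under cold, mild hydroxide conditions that should avoid retro-aldol cleavage and dehydration of the benzylic β-hydroxy ester, the stereocenter not being involved and the crystalline acid offering a point for enrichment by recrystallization.

Step 5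
Reactants: 5 (3S)-3-[3-(benzyloxy)-4,5-dimethoxyphenyl]-3-hydroxypropanoic acid
Product: 7 (4S)-4-[3-(benzyloxy)-4,5-dimethoxyphenyl]oxetan-2-one, via mixed anhydride 6 (not isolated)
Conditions: PhSO2Cl, pyridine, 0 °C
Reagents that add atoms: none
Why: β-Lactonization by carboxyl activation, in which the carboxylate is sulfonylated to the mixed carboxylic–sulfonic anhydride 6 and the β-hydroxyl attacks its acyl carbon in a 4-exo-trig substitution, so that the C–O bond at the stereocenter is never broken and the (S) configuration is retained.

Step 6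
Reactants: 7 (4S)-4-[3-(benzyloxy)-4,5-dimethoxyphenyl]oxetan-2-one; 8 1-fluoro-2,3-dimethoxybenzene
Product: 11 (2S)-2-[3-(benzyloxy)-4,5-dimethoxyphenyl]-7,8-dimethoxy-2,3-dihydro-4H-chromen-4-one, via aryllithium 9 (not isolated), via lithium keto alkoxide 10 (not isolated)
Conditions: 8, n-BuLi, THF, −78 °C; added slowly to 7, THF, −78 °C; then DMPU, −78 °C → rt; aq. NH4Cl
Reagents that add atoms: none
Why: Proposed new method: the four-membered lactone ring O1–C2–C3–C4 of 7 is expanded by two atoms to the six-membered pyranone by formal insertion of the C4a–C8a edge of ring A into its acyl–oxygen bond, run as a one-flask anionic cascade whose closest known reaction types are the σ-insertion of arynes into the N–C(O) bond of β-lactams (which gives 2,3-dihydroquinolin-4-ones), the carbonyl opening of β-lactones by organolithiums to β-hydroxy ketones and the SNAr closure of 2-fluoroaryl ketones to chromanones. Fluorine-directed ortho-lithiation of 8 should give aryllithium 9, whose carbanionic carbon (the future C4a) adds to the strained lactone carbonyl, and acyl–oxygen cleavage of the adduct releases lithium alkoxide 10 with the new ketone ortho to the C–F carbon (the future C8a). The pyranone ring then closes by 6-exo-trig addition–elimination of the alkoxide oxygen O1 at that carbon, activated by the ortho carbonyl, with loss of LiF. No stereocenter is created, because C2 is the carbinol carbon of the lactone and its C–O bond is never broken, so the (S) configuration set in step 3 is carried through with retention. The regiochemistry that a free 3,4-dimethoxybenzyne would not give (an oxygen nucleophile adds meta to the methoxy group beside the triple bond, which would put O1 on the wrong carbon) is fixed here by the substrate, since the fluorine both directs lithiation to its ortho carbon and marks the carbon that receives O1. The step needs monoaddition and a ring closure faster than retro-aldol cleavage or dehydration of 10, which inverse addition at −78 °C, the intramolecular 6-exo geometry with fluoride as leaving group and the dipolar cosolvent DMPU are meant to secure.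

Step 7
Reactants: 11 (2S)-2-[3-(benzyloxy)-4,5-dimethoxyphenyl]-7,8-dimethoxy-2,3-dihydro-4H-chromen-4-one
Product: 12 (2S)-2-(3-hydroxy-4,5-dimethoxyphenyl)-7,8-dimethoxy-2,3-dihydro-4H-chromen-4-one
Conditions: H2 (1 atm), 10% Pd/C, EtOAc, rt
Reagents that add atoms: none
Why: Catalytic hydrogenolysis of the aryl benzyl ether under neutral conditions, which should leave the C2 stereocenter untouched because no base or acid is present to open the pyranone by retro-oxa-Michael reaction, the reaction being stopped after uptake of one equivalent of H2 to spare the C4 ketone and the benzylic C2–O1 bond.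

**Compound list**

1 | methyl 3-hydroxy-4,5-dimethoxybenzoate | COC(=O)c1cc(O)c(OC)c(OC)c1 | starting material
2 | methyl 3-(benzyloxy)-4,5-dimethoxybenzoate | COC(=O)c1cc(OC)c(OC)c(OCc2ccccc2)c1 | intermediate
3 | methyl 3-[3-(benzyloxy)-4,5-dimethoxyphenyl]-3-oxopropanoate | COC(=O)CC(=O)c1cc(OC)c(OC)c(OCc2ccccc2)c1 | intermediate
4 | methyl (3S)-3-[3-(benzyloxy)-4,5-dimethoxyphenyl]-3-hydroxypropanoate | COc1cc([C@@H](O)CC(=O)OC)cc(OCc2ccccc2)c1OC | intermediate
5 | (3S)-3-[3-(benzyloxy)-4,5-dimethoxyphenyl]-3-hydroxypropanoic acid | COc1cc([C@@H](O)CC(=O)O)cc(OCc2ccccc2)c1OC | intermediate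
6 | (3S)-3-[3-(benzyloxy)-4,5-dimethoxyphenyl]-3-hydroxypropanoic benzenesulfonic anhydride (not isolated) | COc1cc([C@@H](O)CC(=O)OS(=O)(=O)c2ccccc2)cc(OCc3ccccc3)c1OC | intermediate
7 | (4S)-4-[3-(benzyloxy)-4,5-dimethoxyphenyl]oxetan-2-one | COc1cc([C@@H]2CC(=O)O2)cc(OCc3ccccc3)c1OC | intermediate
8 | 1-fluoro-2,3-dimethoxybenzene | COc1cccc(F)c1OC | starting material
9 | (2-fluoro-3,4-dimethoxyphenyl)lithium (not isolated) | [Li]c1ccc(OC)c(OC)c1F | intermediate
10 | lithium (1S)-1-[3-(benzyloxy)-4,5-dimethoxyphenyl]-3-(2-fluoro-3,4-dimethoxyphenyl)-3-oxopropan-1-olate (not isolated) | [Li+].COc1cc([C@@H]([O-])CC(=O)c2ccc(OC)c(OC)c2F)cc(OCc3ccccc3)c1OC | intermediate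
11 | (2S)-2-[3-(benzyloxy)-4,5-dimethoxyphenyl]-7,8-dimethoxy-2,3-dihydro-4H-chromen-4-one | COc1cc([C@@H]2CC(=O)c3ccc(OC)c(OC)c3O2)cc(OCc4ccccc4)c1OC | intermediate
12 | (2S)-2-(3-hydroxy-4,5-dimethoxyphenyl)-7,8-dimethoxy-2,3-dihydro-4H-chromen-4-one | COc1cc([C@@H]2CC(=O)c3ccc(OC)c(OC)c3O2)cc(O)c1OC | target

**Step count and risks**

Total step count: 7. Longest linear sequence: 7 steps (1 → 12); fluoroarene 8 enters step 6 directly.

Steps most likely to fail:

Step 6 (proposed new method). What may go wrong: a second addition of aryllithium 9 to the ketone as soon as the lactone adduct collapses. During warming, retro-aldol cleavage or E1cB dehydration of aldolate 10 may also outrun a slow SNAr on the donor-substituted fluoroarene, with loss of material or of enantiomeric purity. The fallback uses known chemistry, closes the ring at C2–O1 by a Mitsunobu reaction with inversion, sets out from 3 and comes back at 11. Hydrogenation of 3 with the enantiomeric catalyst [RuCl2((S)-BINAP)] should give methyl (3R)-3-[3-(benzyloxy)-4,5-dimethoxyphenyl]-3-hydroxypropanoate F1. Me(MeO)NH·HCl with i-PrMgCl (THF, −20 °C) converts it into (3R)-3-[3-(benzyloxy)-4,5-dimethoxyphenyl]-3-hydroxy-N-methoxy-N-methylpropanamide F2. 1,2-Dimethoxy-3-(methoxymethoxy)benzene F3 (from 2,3-dimethoxyphenol, MOMCl, i-Pr2NEt) is lithiated ortho to the MOM ether (n-BuLi, THF, 0 °C) to [3,4-dimethoxy-2-(methoxymethoxy)phenyl]lithium F4. Used in excess to allow for the free hydroxyl, this is acylated by F2 to give (3R)-3-[3-(benzyloxy)-4,5-dimethoxyphenyl]-1-[3,4-dimethoxy-2-(methoxymethoxy)phenyl]-3-hydroxypropan-1-one F5. HCl in MeOH at 0 °C removes the MOM group to give (3R)-3-[3-(benzyloxy)-4,5-dimethoxyphenyl]-3-hydroxy-1-(2-hydroxy-3,4-dimethoxyphenyl)propan-1-one F6. PPh3 and DIAD (THF, 0 °C) then close the pyranone by SN2 attack of the phenol oxygen at the carbinol carbon with inversion, which should give 11 with the (2S) configuration.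

Step 5. What may go wrong: sulfonylation of the benzylic hydroxyl in competition with the carboxylate, followed by elimination to the cinnamic acid, or ionization and decarboxylation of the benzylic β-lactone during work-up. The fallback builds the lactone by cycloaddition instead of lactonization, sets out from 2 and comes back at 7. LiAlH4 (THF, 0 °C) should reduce 2 to [3-(benzyloxy)-4,5-dimethoxyphenyl]methanol F7, and MnO2 (CH2Cl2, rt) should oxidize it to 3-(benzyloxy)-4,5-dimethoxybenzaldehyde F8. A catalytic asymmetric ketene–aldehyde [2+2] cycloaddition then gives 7 directly without a free β-hydroxy acid: acetyl chloride, i-Pr2NEt, LiClO4 and O-trimethylsilylquinine or O-trimethylsilylquinidine (whichever pseudoenantiomer delivers the (S)-lactone), CH2Cl2/Et2O, −40 °C.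

Step 7. What may go wrong: over-reduction, either hydrogenolysis of the benzylic C2–O1 bond (opening of the pyranone to the dihydrochalcone) or reduction of the C4 ketone. The fallback replaces hydrogenolysis by a Lewis-acid debenzylation, sets out from 11 and ends at 12: BCl3 with pentamethylbenzene as cation scavenger (CH2Cl2, −78 °C), which should spare the methyl ethers since none is chelated to the carbonyl. It makes no new compound (F0).

Further compounds
F1 | step 6 | methyl (3R)-3-[3-(benzyloxy)-4,5-dimethoxyphenyl]-3-hydroxypropanoate | COc1cc([C@H](O)CC(=O)OC)cc(OCc2ccccc2)c1OC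
F2 | step 6 | (3R)-3-[3-(benzyloxy)-4,5-dimethoxyphenyl]-3-hydroxy-N-methoxy-N-methylpropanamide | COc1cc([C@H](O)CC(=O)N(C)OC)cc(OCc2ccccc2)c1OC
F3 | step 6 | 1,2-dimethoxy-3-(methoxymethoxy)benzene | COCOc1cccc(OC)c1OC
F4 | step 6 | [3,4-dimethoxy-2-(methoxymethoxy)phenyl]lithium | [Li]c1ccc(OC)c(OC)c1OCOC
F5 | step 6 | (3R)-3-[3-(benzyloxy)-4,5-dimethoxyphenyl]-1-[3,4-dimethoxy-2-(methoxymethoxy)phenyl]-3-hydroxypropan-1-one | COc1cc([C@H](O)CC(=O)c2ccc(OC)c(OC)c2OCOC)cc(OCc3ccccc3)c1OC
F6 | step 6 | (3R)-3-[3-(benzyloxy)-4,5-dimethoxyphenyl]-3-hydroxy-1-(2-hydroxy-3,4-dimethoxyphenyl)propan-1-one | COc1cc([C@H](O)CC(=O)c2ccc(OC)c(OC)c2O)cc(OCc3ccccc3)c1OC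
F7 | step 5 | [3-(benzyloxy)-4,5-dimethoxyphenyl]methanol | COc1cc(CO)cc(OCc2ccccc2)c1OC
F8 | step 5 | 3-(benzyloxy)-4,5-dimethoxybenzaldehyde | COc1cc(C=O)cc(OCc2ccccc2)c1OC
F0 | step 7 | none | none
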